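We charge 0.74 M of starting material and must choose how much partner goes beside it. The flasks, the readings and the questions are these.

| flask | starting material | partner | remark | time |
|---|---|---|---|---|
| winter | 0.74 M | 0.12 M | run made earlier |  |
| midnight | 0.74 M | 0.85 M | run made earlier |  |
| zeta | 0.74 M | 0.0800 M |  | 3.0 h |
| beta | 0.74 M | 0.200 M |  | 3.0 h |
| delta | 0.74 M | 0.600 M |  | 3.0 h |

| run | time / min | single product / % | starting material / % |
|---|---|---|---|
| winter | 8.00 | 3.1 | 92.7 |
| winter | 25.0 | 3.0 | 92.7 |
| winter | 40.0 | 3.1 | 93.4 |
| winter | 60.0 | 3.0 | 92.0 |
| winter | 90.0 | 3.1 | 91.6 |
| midnight | 20.0 | 16.8 | 57.3 |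
| midnight | 40.0 | 18.0 | 56.3 |
| midnight | 50.0 | 16.2 | 55.1 |
| midnight | 80.0 | 16.8 | 56.3 |
| midnight | 90.0 | 17.5 | 57.1 |

(standard deviation of a reading: 0.5 percentage points)

* amount of single product at the end, in percent of the starting material charged for zeta, beta, delta, in this order
* the shape of the row from first to last (hardly changes / falls, then rises / falls all the way / rises, then falls / rises all the way)

- the numbers in the tables scatter by 0.5 percentage points (one standard deviation)
- "hardly changes" means that all values lie within two and a half points (for a concentration: within two and a half percent of the largest)

1. The clock is not our choice to make. The winter product stays between 3.0% and 3.1% from 8.00 min to 90.0 min, and the midnight product stays between 16.2% and 18.0% from 20.0 min to 90.0 min. So we take readings at 3.0 h to lie on the same plateaus, leave the time alone and change the partner.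

2. We look for what holds still while the partner charge changes by a factor of 7.08. The winter readings of starting material average 92.5%, which gives 0.651 L mol⁻¹. The midnight readings average 56.4%, which gives 0.673 L mol⁻¹. Their mean is 0.662 L mol⁻¹, and we freeze it as the reach: the natural logarithm of charged over left starting material, per molar of partner charged.

3. A second reading holds still as well. The readings put the single product at 40.7% of the starting material lost in winter and 39.1% in midnight, so we freeze the share at 39.9%.

4. Our own reckoning takes the fraction left as exp(−reach × partner charged) and the product as share × fraction lost. This gives 2.06% for zeta, 4.95% for beta and 13.1% for delta. Delta promises more product than the other two, so delta's 0.600 M is the charge we would choose.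

5. The forecast, reasoning that “each has already reached equilibrium”, gives 2.1%, 5.1% and 13%, and rises all the way. Its beta figure stands above our 4.95%.

The flasks give 1.96%, 4.75% and 12.9% of single product, and the row rises all the way.

    partner + other mono adduct → double product (k = 0.150 L mol⁻¹ min⁻¹)
    starting material + partner → other mono adduct (k = 0.0930 L mol⁻¹ min⁻¹)
    starting material + partner → single product (k = 0.0610 L mol⁻¹ min⁻¹)
    partner → decomposed reagent (k = 0.130 min⁻¹)
    partner + single product → double product (k = 7.70 × 10⁻⁴ L mol⁻¹ min⁻¹)

In delta at 3.00 h the partner, the limiting reagent, stands at 0% of its charge with the starting material at 67.4%, and a reading at 30.0 h leaves the delta single product where it was. Read from delta's end, the reach is 0.657 L mol⁻¹. Our frozen reach on zeta's 0.0800 M of partner leaves 94.8% of the starting material, and zeta ends with 95.1%.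

The data were generated by integration for an exercise.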